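**Retrosynthetic overview**

1. The core is numbered as tetracyclo[6.4.0.0(2,7).0(3,6)]dodecane: ring A = cyclohexane (C1, C8–C12), ring B = C1/C2/C7/C8, ring C = C2/C3/C6/C7, ring D = C3–C6, chain on C10. The strategy rests on ring C: its rail bonds C2–C3 and C6–C7 are the only links between the A/B half and ring D, and the chain-free core has a mirror plane (through the midpoints of C1–C8, C2–C7, C3–C6, C4–C5, C10–C11).
2. The C10 side chain is cut at an exocyclic C10=C bond (hydrogenation, then Wittig), giving the C10 ketone 18 and the glyceryl-oxyoctyl phosphonium salt 22.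
3. Ketone 18 comes from the meso 10,11-diol 15 by lipase desymmetrisation, oxidation and SmI2 deoxygenation.
4. Key disconnection: C2–C3 and C6–C7 are cut together, giving the meso bicyclo[4.2.0]oct-7-ene acetonide 10 and cyclobutene 13 (CuOTf-sensitised [2+2]).
5. Ring order: ring A (cyclohexa-1,4-diene), ring B (dichloroketene [2+2], then Shapiro to the cyclobutene), ring D (preformed as cyclobutene), ring C last.

Key step: step 9

Assumptions on the chemistry: the lipase is taken to acylate the (R)-configured carbinol C11 of meso diol 15, as the empirical rule for secondary alcohols predicts; this choice fixes the absolute configuration of the route. Compounds 6–9 are racemic and drawn as one enantiomer; 10, 14 and 15 are meso.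

**Step 1**
Reactants: 1 cyclohexa-1,4-diene
Product: 2 cis-cyclohex-4-ene-1,2-diol (meso)
Conditions: K2OsO4·2H2O (1 mol%), NMO (1.0 equiv), diene (3 equiv), acetone/H2O, 0 °C to rt
Reagents that add atoms: N-methylmorpholine N-oxide, C[N+]1([O-])CCOCC1; water, O
Why: Osmium-catalysed cis-dihydroxylation with NMO as terminal oxidant adds both oxygens to one face of one alkene, which sets the cis (meso) diol, and limiting oxidant with excess diene should hold the reaction at the mono-diol.

**Step 2**
Reactants: 2 cis-cyclohex-4-ene-1,2-diol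
Product: 3 cis-2,2-dimethyl-3a,4,7,7a-tetrahydro-1,3-benzodioxole (meso acetonide)
Conditions: Me2C(OMe)2, TsOH·H2O (cat.), acetone, rt
Reagents that add atoms: 2,2-dimethoxypropane, COC(C)(C)OC
Why: Acid-catalysed transketalisation (acetonide formation) of a cis-1,2-diol is fast and leaves the isolated alkene untouched.

**Step 3**
Reactants: 3 meso acetonide; 4 trichloroacetyl chloride
Product: 6 racemic 8,8-dichloro-3,4-(isopropylidenedioxy)-cis-bicyclo[4.2.0]octan-7-one (cyclobutanone anti to the dioxolane), via dichloroketene 5 (not isolated)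
Conditions: Zn–Cu couple, Et2O/DME, sonication, 15–25 °C
Reagents that add atoms: none
Why: Thermal ketene–alkene [2+2] cycloaddition of dichloroketene (formed by zinc dechlorination of 4) is suprafacial on the alkene, so the new ring fusion is cis, and the ketene should approach the face anti to the folded dioxolane, with DME tying up ZnCl2 to spare the acetonide.

**Step 4**
Reactants: 6 dichlorocyclobutanone
Product: 7 racemic 3,4-(isopropylidenedioxy)-cis-bicyclo[4.2.0]octan-7-one
Conditions: Zn dust, NH4Cl, MeOH, rt
Reagents that add atoms: none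
Why: Zinc-mediated reductive dehalogenation of the α,α-dichloro ketone under near-neutral buffering removes both chlorines without touching the acetonide or the ring-fusion centres.

**Step 5**
Reactants: 7 cyclobutanone
Product: 8 tosylhydrazone of 7
Conditions: TsNHNH2, MeOH, rt
Reagents that add atoms: p-toluenesulfonyl hydrazide, Cc1ccc(cc1)S(=O)(=O)NN
Why: Hydrazone condensation of the strained, electrophilic cyclobutanone is fast at room temperature and needs no added acid that could open the acetonide.

**Step 6**
Reactants: 8 tosylhydrazone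
Product: 10 meso 3,4-(isopropylidenedioxy)-cis-bicyclo[4.2.0]oct-7-ene (dioxolane anti to the cyclobutene), via cyclobutenyllithium 9 (not isolated)
Conditions: n-BuLi (2.5 equiv), TMEDA, THF, −78 °C to rt; then H2O
Reagents that add atoms: none
Why: Shapiro reaction: deprotonation at N–H and at the less substituted α-CH2, loss of sulfinate and N2, and protonation of the alkenyllithium give the C7=C8 cyclobutene regioselectively and avoid the cyclobutylidene carbene that would ring-contract under Bamford–Stevens conditions; the product regains its mirror plane.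

**Step 7**
Reactants: 11 cyclobutanol
Product: 12 cyclobutyl p-toluenesulfonate
Conditions: TsCl, pyridine, 0 °C
Reagents that add atoms: p-toluenesulfonyl chloride, Cc1ccc(cc1)S(Cl)(=O)=O
Why: Sulfonylation of an unhindered secondary alcohol in pyridine is routine.

**Step 8**
Reactants: 12 cyclobutyl p-toluenesulfonate
Product: 13 cyclobutene
Conditions: KOtBu, DMSO, 70 °C, product swept with N2 into a −78 °C trap
Reagents that add atoms: none
Why: E2 elimination of the secondary tosylate gives cyclobutene, which leaves the hot mixture as a gas (b.p. about 2 °C) and is condensed cold, so it cannot react further.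

**Step 9**
Reactants: 10 meso bicyclo[4.2.0]oct-7-ene acetonide; 13 cyclobutene
Product: 14 meso 10,11-(isopropylidenedioxy)tetracyclo[6.4.0.0(2,7).0(3,6)]dodecane (all ring fusions cis, rings A/C anti across ring B, rings B/D anti across ring C, dioxolane anti to ring B)
Conditions: (CuOTf)2·C6H6 (5 mol%), 13 (15 equiv), Et2O, hν 254 nm, sealed quartz tube, −10 °C
Reagents that add atoms: none
Why: Both alkenes bind monovalent copper, and excitation of the bis(alkene) complex couples the two ligands through a copper-bound 1,4-diradicaloid that collapses to the cyclobutane; this is the CuOTf-catalysed [2+2] photocycloaddition, whose closest known cases are the photodimerisations of cyclobutene-type and other strained cycloalkenes and the mixed couplings of two cycloalkenes. Ring C closes intermolecularly by forming both rail bonds C2–C3 and C6–C7, the second by ring closure of the diradicaloid inside the copper coordination sphere. C2 and C7 are set by copper binding to the exo face of 10, because the cyclohexane CH2 groups block the concave face. C3 and C6 are cis because both bonds form on one face of the small ring of 13, and rings B and D end up anti across ring C because the two four-membered rings avoid each other on copper. The selectivity needed is crossed over homo coupling, which the large excess of volatile 13 should secure: 10 is the outnumbered ligand, and the homodimer of 13 is removed by evaporation. As 10 and 14 are meso, only relative configuration is at stake.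

**Step 10**
Reactants: 14 ladder acetonide
Product: 15 meso tetracyclo[6.4.0.0(2,7).0(3,6)]dodecane-10,11-diol (cis-diol, hydroxyls anti to ring B)
Conditions: 1 M aq. HCl, THF, rt
Reagents that add atoms: none
Why: Acid-catalysed acetal hydrolysis frees the cis-diol, and the saturated ladder core has no acid-labile function.

**Step 11**
Reactants: 15 meso diol
Product: 16 (10S,11R)-11-acetoxytetracyclo[6.4.0.0(2,7).0(3,6)]dodecan-10-ol
Conditions: Burkholderia cepacia lipase (immobilised), vinyl acetate, t-BuOMe, 30 °C
Reagents that add atoms: vinyl acetate, CC(=O)OC=C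
Why: Lipase-catalysed enantiotopos-selective transesterification, made irreversible by loss of acetaldehyde, should acylate only the (R)-carbinol C11 in the chiral active site, which sets the absolute configuration; the monoacetate is carried on at once, without base, to avoid 1,2-acyl migration.

**Step 12**
Reactants: 16 monoacetate
Product: 17 (11R)-11-acetoxytetracyclo[6.4.0.0(2,7).0(3,6)]dodecan-10-one
Conditions: Dess–Martin periodinane, CH2Cl2, 0 °C to rt
Reagents that add atoms: none
Why: Dess–Martin oxidation of the remaining secondary alcohol is fast and non-basic, so the acetate stays on C11 and the carbonyl is placed on C10.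

**Step 13**
Reactants: 17 α-acetoxy ketone
Product: 18 tetracyclo[6.4.0.0(2,7).0(3,6)]dodecan-10-one (single enantiomer)
Conditions: SmI2 (2.2 equiv), THF/MeOH, −78 °C
Reagents that add atoms: none
Why: Reductive cleavage of the α-acyloxy ketone by divalent samarium (two single-electron transfers, loss of acetate, protonation of the samarium enolate) removes the C11 oxygen; no stereocentre is α to the carbonyl, so the chirality now carried by the carbonyl position is stable.

**Step 14**
Reactants: 19 cis-2-phenyl-1,3-dioxan-5-ol; 20 1,8-dibromooctane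
Product: 21 cis-5-(8-bromooctyloxy)-2-phenyl-1,3-dioxane
Conditions: NaH, 20 (4 equiv), n-Bu4NI (cat.), DMF/THF, 0 °C to rt
Reagents that add atoms: none
Why: Williamson ether synthesis of the secondary alkoxide with a fourfold excess of the primary dibromide suppresses double alkylation.

**Step 15**
Reactants: 21 bromide
Product: 22 [8-(cis-2-phenyl-1,3-dioxan-5-yloxy)octyl]triphenylphosphonium bromide
Conditions: PPh3, MeCN, reflux
Reagents that add atoms: triphenylphosphine, c1ccc(cc1)P(c1ccccc1)c1ccccc1
Why: SN2 quaternisation of triphenylphosphine by a primary bromide is reliable, and the acetal is inert to it.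

**Step 16**
Reactants: 22 phosphonium bromide; 18 ketone
Product: 24 cis-5-[8-(tetracyclo[6.4.0.0(2,7).0(3,6)]dodecan-10-ylidene)octyloxy]-2-phenyl-1,3-dioxane (E/Z mixture), via phosphonium ylide 23 (not isolated)
Conditions: NaHMDS, THF, 0 °C; then 18, 0 °C to rt
Reagents that add atoms: none
Why: Wittig olefination of the unhindered cyclohexanone with a non-stabilised ylide gives the trisubstituted exocyclic alkene, whose E/Z isomers both lead to the same hydrogenation product.

**Step 17**
Reactants: 24 exocyclic alkene
Product: 25 cis-5-[8-((10S)-tetracyclo[6.4.0.0(2,7).0(3,6)]dodecan-10-yl)octyloxy]-2-phenyl-1,3-dioxane (chain cis to ring B)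
Conditions: H2 (1 atm), [Ir(cod)(PCy3)(py)]PF6 (5 mol%), CH2Cl2, rt
Reagents that add atoms: none
Why: Homogeneous catalytic syn hydrogenation should deliver hydrogen to C10 from the convex face of ring A (the face of the C1–H and C8–H bonds, away from ring B and its inward-pointing C2–H and C7–H), which places the chain cis to ring B; the iridium catalyst leaves the benzylidene acetal and the strained cyclobutanes alone.

**Step 18**
Reactants: 25 benzylidene acetal
Product: 26 2-[8-((10S)-tetracyclo[6.4.0.0(2,7).0(3,6)]dodecan-10-yl)octyloxy]propane-1,3-diol (target)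
Conditions: AcOH/H2O/THF (4:1:1), 55 °C
Reagents that add atoms: none
Why: Mild acid-catalysed acetal hydrolysis frees the 1,3-diol as benzaldehyde is lost, under conditions the saturated ladder hydrocarbon tolerates.

**Compound list**

1 | cyclohexa-1,4-diene | C1=CCC=CC1 | starting material
2 | cis-cyclohex-4-ene-1,2-diol (meso) | O[C@@H]1[C@H](O)CC=CC1 | intermediate
3 | cis-2,2-dimethyl-3a,4,7,7a-tetrahydro-1,3-benzodioxole (meso) | CC1(C)O[C@@H]2[C@H](O1)CC=CC2 | intermediate
4 | trichloroacetyl chloride | ClC(=O)C(Cl)(Cl)Cl | starting material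
5 | dichloroketene | ClC(Cl)=C=O | intermediate
6 | racemic 8,8-dichloro-3,4-(isopropylidenedioxy)-cis-bicyclo[4.2.0]octan-7-one, cyclobutanone anti to dioxolane | CC1(C)O[C@@H]2[C@H](O1)C[C@@H]3[C@H](C2)C(=O)C3(Cl)Cl | intermediate
7 | racemic 3,4-(isopropylidenedioxy)-cis-bicyclo[4.2.0]octan-7-one | CC1(C)O[C@@H]2[C@H](O1)C[C@@H]3[C@H](C2)C(=O)C3 | intermediate
8 | tosylhydrazone of 7 | CC1(C)O[C@@H]2[C@H](O1)C[C@@H]3[C@H](C2)C(=NNS(=O)(=O)c4ccc(C)cc4)C3 | intermediate
9 | 7-lithio-3,4-(isopropylidenedioxy)-cis-bicyclo[4.2.0]oct-7-ene | CC1(C)O[C@@H]2[C@H](O1)C[C@@H]3[C@H](C2)C([Li])=C3 | intermediate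
10 | meso 3,4-(isopropylidenedioxy)-cis-bicyclo[4.2.0]oct-7-ene, dioxolane anti to cyclobutene | CC1(C)O[C@@H]2[C@H](O1)C[C@@H]3[C@H](C2)C=C3 | intermediate
11 | cyclobutanol | OC1CCC1 | starting material
12 | cyclobutyl p-toluenesulfonate | Cc1ccc(cc1)S(=O)(=O)OC1CCC1 | intermediate
13 | cyclobutene | C1=CCC1 | intermediate
14 | meso 10,11-(isopropylidenedioxy)tetracyclo[6.4.0.0(2,7).0(3,6)]dodecane, cis-anti-cis-anti-cis ladder, dioxolane anti to ring B | CC1(C)O[C@@H]2[C@H](O1)C[C@@H]3[C@H](C2)[C@H]2[C@@H]4CC[C@@H]4[C@@H]32 | intermediate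
15 | meso tetracyclo[6.4.0.0(2,7).0(3,6)]dodecane-10,11-diol | O[C@@H]1[C@H](O)C[C@@H]2[C@H](C1)[C@H]1[C@@H]3CC[C@@H]3[C@@H]21 | intermediate
16 | (10S,11R)-11-acetoxytetracyclo[6.4.0.0(2,7).0(3,6)]dodecan-10-ol | O[C@@H]1[C@H](OC(C)=O)C[C@@H]2[C@H](C1)[C@H]1[C@@H]3CC[C@@H]3[C@@H]21 | intermediate
17 | (11R)-11-acetoxytetracyclo[6.4.0.0(2,7).0(3,6)]dodecan-10-one | O=C1[C@H](OC(C)=O)C[C@@H]2[C@H](C1)[C@H]1[C@@H]3CC[C@@H]3[C@@H]21 | intermediate
18 | tetracyclo[6.4.0.0(2,7).0(3,6)]dodecan-10-one, single enantiomer | O=C1CC[C@@H]2[C@H](C1)[C@H]1[C@@H]3CC[C@@H]3[C@@H]21 | intermediate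
19 | cis-2-phenyl-1,3-dioxan-5-ol | O[C@H]1CO[C@@H](c2ccccc2)OC1 | starting material
20 | 1,8-dibromooctane | BrCCCCCCCCBr | starting material
21 | cis-5-(8-bromooctyloxy)-2-phenyl-1,3-dioxane | c1ccccc1[C@@H]2OC[C@@H](CO2)OCCCCCCCCBr | intermediate
22 | [8-(cis-2-phenyl-1,3-dioxan-5-yloxy)octyl]triphenylphosphonium bromide | [Br-].c1ccccc1[C@@H]2OC[C@@H](CO2)OCCCCCCCC[P+](c3ccccc3)(c4ccccc4)c5ccccc5 | intermediate
23 | phosphonium ylide from 22 | c1ccccc1[C@@H]2OC[C@@H](CO2)OCCCCCCCC=P(c3ccccc3)(c4ccccc4)c5ccccc5 | intermediate
24 | cis-5-[8-(tetracyclo[6.4.0.0(2,7).0(3,6)]dodecan-10-ylidene)octyloxy]-2-phenyl-1,3-dioxane, E/Z mixture | c1ccccc1[C@@H]2OC[C@@H](CO2)OCCCCCCCC=C1CC[C@@H]2[C@H](C1)[C@H]1[C@@H]3CC[C@@H]3[C@@H]21 | intermediate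
25 | cis-5-[8-((10S)-tetracyclo[6.4.0.0(2,7).0(3,6)]dodecan-10-yl)octyloxy]-2-phenyl-1,3-dioxane | c1ccccc1[C@@H]2OC[C@@H](CO2)OCCCCCCCC[C@H]1CC[C@@H]2[C@H](C1)[C@H]1[C@@H]3CC[C@@H]3[C@@H]21 | intermediate
26 | 2-[8-((10S)-tetracyclo[6.4.0.0(2,7).0(3,6)]dodecan-10-yl)octyloxy]propane-1,3-diol (CNP0193334.1) | OCC(CO)OCCCCCCCC[C@H]1CC[C@@H]2[C@H](C1)[C@H]1[C@@H]3CC[C@@H]3[C@@H]21 | target

**Step count**

Total: 18 steps. Longest linear sequence: 14 steps (steps 1–6, 9–13, 16–18); cyclobutene (steps 7–8) and the phosphonium salt (steps 14–15) are made in side branches.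

**Three steps most likely to fail**

Step 9 (key step). The crossed coupling may lose out to homodimerisation of 13 and of 10 on copper, or conversion of 10 may stall as the catalyst is consumed. The fallback sets out from 10 and comes back at 14. Ring C is closed instead by an enone–alkene [2+2] photocycloaddition, in which only the enone absorbs, so the crossing is inherent. Compound 10 is irradiated (350 nm, CH2Cl2, −40 °C) with cyclopent-2-en-1-one to give the exo, cis-anti-cis tetracyclic cyclopentanone F1. Claisen formylation (HCO2Et, NaH, THF) gives the hydroxymethylene ketone F2. Deformylative Regitz diazo transfer (MsN3, Et3N, MeCN) gives the α-diazoketone F3. Photochemical Wolff ring contraction in THF/H2O turns the five-membered ring into ring D and gives the ladder carboxylic acid F4. Barton decarboxylation through the N-acyloxypyridine-2-thione ester F5 (DCC, 2-mercaptopyridine N-oxide; then t-BuSH in excess as a fast hydrogen donor, visible light) gives 14.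

Step 11. The enzyme may select the other enantiotopic hydroxyl or select poorly, and the cis-1,2-diol monoacetate may lose enantiopurity through 1,2-acyl migration. The fallback sets out from 15 and comes back at 18. It uses a small-molecule catalyst available in both mirror-image forms and a less mobile acyl group. Monobenzoylation catalysed by divalent copper triflate Cu(OTf)2 and Ph-BOX (BzCl, K2CO3, CH2Cl2, 0 °C), with the ligand antipode that acylates C11, gives the (10S,11R)-monobenzoate F6. Dess–Martin oxidation gives the α-benzoyloxy ketone F7, and SmI2 (THF/MeOH, −78 °C) gives 18.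

Step 17. Hydrogen delivery to the remote exocyclic alkene may discriminate poorly between the two faces, giving C10 epimers that are hard to separate at the hydrocarbon-like stage. The fallback sets out from 18 (with 21 from the side branch) and comes back at 25. C10 is set by stereospecific substitution instead. Reduction of 18 with LiBH(s-Bu)3 (THF, −78 °C) from the convex face should give the concave-face alcohol F8, and the epimeric alcohol is removed by chromatography at this polar stage. Appel bromination (CBr4, PPh3, CH2Cl2) with inversion gives the bromide F9. SN2 coupling with inversion (CuI cat., TMEDA, LiOMe, THF, 0 °C) with the Grignard reagent F10, made from 21 and Mg in THF, gives 25.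

**Further compounds**

F1 | step 9 | tetracyclic cyclopentanone photoadduct of 10 and cyclopent-2-en-1-one (racemic, cis-anti-cis) | CC1(C)O[C@@H]2[C@H](O1)C[C@@H]3[C@H](C2)[C@H]2[C@@H]4C(=O)CC[C@@H]4[C@@H]32
F2 | step 9 | hydroxymethylene ketone from F1 | CC1(C)O[C@@H]2[C@H](O1)C[C@@H]3[C@H](C2)[C@H]2[C@@H]4C(=O)C(=CO)C[C@@H]4[C@@H]32
F3 | step 9 | α-diazoketone from F2 | CC1(C)O[C@@H]2[C@H](O1)C[C@@H]3[C@H](C2)[C@H]2[C@@H]4C(=O)C(=[N+]=[N-])C[C@@H]4[C@@H]32
F4 | step 9 | 10,11-(isopropylidenedioxy)tetracyclo[6.4.0.0(2,7).0(3,6)]dodecane-4-carboxylic acid (epimers at C4) | CC1(C)O[C@@H]2[C@H](O1)C[C@@H]3[C@H](C2)[C@H]2[C@@H]4C(C(O)=O)C[C@@H]4[C@@H]32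
F5 | step 9 | N-acyloxypyridine-2-thione (Barton) ester of F4 | CC1(C)O[C@@H]2[C@H](O1)C[C@@H]3[C@H](C2)[C@H]2[C@@H]4C(C(=O)ON5C=CC=CC5=S)C[C@@H]4[C@@H]32
F6 | step 11 | (10S,11R)-11-benzoyloxytetracyclo[6.4.0.0(2,7).0(3,6)]dodecan-10-ol | O[C@@H]1[C@H](OC(=O)c2ccccc2)C[C@@H]2[C@H](C1)[C@H]1[C@@H]3CC[C@@H]3[C@@H]21
F7 | step 11 | (11R)-11-benzoyloxytetracyclo[6.4.0.0(2,7).0(3,6)]dodecan-10-one | O=C1[C@H](OC(=O)c2ccccc2)C[C@@H]2[C@H](C1)[C@H]1[C@@H]3CC[C@@H]3[C@@H]21
F8 | step 17 | tetracyclo[6.4.0.0(2,7).0(3,6)]dodecan-10-ol, hydroxyl cis to ring B | O[C@H]1CC[C@@H]2[C@H](C1)[C@H]1[C@@H]3CC[C@@H]3[C@@H]21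
F9 | step 17 | 10-bromotetracyclo[6.4.0.0(2,7).0(3,6)]dodecane, bromine trans to ring B | Br[C@@H]1CC[C@@H]2[C@H](C1)[C@H]1[C@@H]3CC[C@@H]3[C@@H]21
F10 | step 17 | [8-(cis-2-phenyl-1,3-dioxan-5-yloxy)octyl]magnesium bromide | c1ccccc1[C@@H]2OC[C@@H](CO2)OCCCCCCCC[Mg]Br
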